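Ring B is disconnected at C8–C9. With C12 at the ester level, the C8 tertiary carbinol, C9, C11 and C12 of the target form a γ-hydroxy ester, the product pattern of a ketone ketyl adding to the β-carbon of an enoate. A single SmI2-mediated cyclisation of a ring A methyl ketone onto its own (E)-enoate should therefore close ring B, join C8 to C9 beside the quaternary C10 and set both C8 and C9. Its precursor is a monocyclic ring A keto enoate whose C5 and C10 centres come from a catalytic asymmetric Diels–Alder reaction; the equatorial C3 bromide and the lactate-derived C13 carbinol are installed after ring closure.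

Key step: step 12

Assumption: the (S)-configured oxazaborolidinium of step 5 is taken to expose the Re face at the α-carbon of the s-trans enal, as it does for simple 2-substituted acroleins; if the sense proved opposite, its mirror image would be used without other change.

Numbering: locants C1–C20 are labdane locants throughout (ring A = C1–C5, C10; ring B = C5–C10).

Step 1
Reactants: 1 ethyl levulinate
Product: 2 ethyl 3-(2-methyl-1,3-dioxolan-2-yl)propanoate
Conditions: HOCH2CH2OH, p-TsOH·H2O (cat.), toluene, reflux, Dean–Stark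
Reagents that add atoms: ethylene glycol, OCCO
Why: Acid-catalysed ketalisation with azeotropic removal of water masks the methyl ketone (the future C8 carbonyl) and leaves the ester free.

Step 2
Reactants: 2 ethyl 3-(2-methyl-1,3-dioxolan-2-yl)propanoate
Product: 3 3-(2-methyl-1,3-dioxolan-2-yl)propanal
Conditions: i-Bu2AlH (1.05 equiv), CH2Cl2, −78 °C; aq. KNaC4H4O6
Reagents that add atoms: none
Why: Partial hydride reduction of an ester at low temperature stops at the aluminium hemiacetal, which should release the aldehyde on work-up.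

Step 3
Reactants: 3 3-(2-methyl-1,3-dioxolan-2-yl)propanal; 4 2-(triphenylphosphoranylidene)propanal
Product: 5 (E)-2-methyl-5-(2-methyl-1,3-dioxolan-2-yl)pent-2-enal
Conditions: toluene, 90 °C
Reagents that add atoms: none
Why: Wittig olefination with a stabilised formyl ylide should give the (E)-trisubstituted enal, whose geometry later fixes the relative configuration of C5 and C10.

Step 4
Reactants: 6 but-3-en-2-one
Product: 7 2-(tert-butyldimethylsilyloxy)buta-1,3-diene
Conditions: TBSOTf, Et3N, Et2O, 0 °C
Reagents that add atoms: tert-butyldimethylsilyl triflate, CC(C)(C)[Si](C)(C)OS(=O)(=O)C(F)(F)F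
Why: Soft enolisation and O-silylation of the methyl ketone (silyl enol ether formation) should give the electron-rich 2-silyloxydiene.

Step 5
Reactants: 5 (E)-2-methyl-5-(2-methyl-1,3-dioxolan-2-yl)pent-2-enal; 7 2-(tert-butyldimethylsilyloxy)buta-1,3-diene
Product: 8 (1R,6R)-4-(tert-butyldimethylsilyloxy)-1-methyl-6-[2-(2-methyl-1,3-dioxolan-2-yl)ethyl]cyclohex-3-ene-1-carbaldehyde
Conditions: (S)-3,3-diphenyl-1-(2-methylphenyl)tetrahydro-1H,3H-pyrrolo[1,2-c][1,3,2]oxazaborole (20 mol %), HN(SO2CF3)2 (18 mol %), CH2Cl2, −78 → −40 °C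
Reagents that add atoms: none
Why: In this catalytic enantioselective Diels–Alder reaction the 2-silyloxy group directs the diene CH2 next to it onto the enal β-carbon (C5), so the formyl-bearing C10 ends para to C3, the (E)-enal geometry places the C10 methyl cis to the C5 side chain by suprafacial addition, and the chiral oxazaborolidinium shields one face of the coordinated enal so that C5 and C10 are set absolutely.

Step 6
Reactants: 8 Diels–Alder aldehyde; 9 trimethyl phosphonoacetate
Product: 10 methyl (E)-3-[(1R,6R)-4-(tert-butyldimethylsilyloxy)-1-methyl-6-[2-(2-methyl-1,3-dioxolan-2-yl)ethyl]cyclohex-3-en-1-yl]prop-2-enoate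
Conditions: NaH, THF, 0 °C; then 8, 0 °C → rt
Reagents that add atoms: none
Why: Horner–Wadsworth–Emmons olefination of the non-enolisable neopentyl aldehyde should give the (E)-enoate (C9=C11–C12), the silyl enol ether and ketal being inert to the non-aqueous base.

Step 7
Reactants: 10 silyl enol ether enoate
Product: 11 methyl (E)-3-[(1S,6R)-1-methyl-6-[2-(2-methyl-1,3-dioxolan-2-yl)ethyl]-4-oxocyclohex-2-en-1-yl]prop-2-enoate
Conditions: Pd(OAc)2 (1.1 equiv), MeCN, rt → 40 °C
Reagents that add atoms: none
Why: Saegusa–Ito oxidation palladates the C2=C3 silyl enol ether at C2 and eliminates a C1 hydrogen, so the C1=C2 enone forms regiospecifically and C4 becomes the only enolisable carbon.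

Step 8
Reactants: 11 C1=C2 enone
Product: 15 methyl (E)-3-[(1S,6S)-1,5,5-trimethyl-6-[2-(2-methyl-1,3-dioxolan-2-yl)ethyl]-4-oxocyclohex-2-en-1-yl]prop-2-enoate, via lithium dienolate 12 (not isolated), via monomethyl enone 13 (not isolated), via methylated lithium dienolate 14 (not isolated)
Conditions: LiN(i-Pr)2 (1.1 equiv), THF, −78 °C; MeI; then LiN(i-Pr)2 (1.2 equiv), −78 °C; MeI, DMPU, −78 → 0 °C
Reagents that add atoms: iodomethane, CI
Why: This α′-alkylation of a cyclohexenone through its cross-conjugated lithium dienolate can only occur at C4 (C10 is quaternary and the enoate has no acidic hydrogen), so two deprotonation–methylation cycles should build the C4 gem-dimethyl group without regiochemical ambiguity.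

Step 9
Reactants: 15 4,4-dimethyl enone
Product: 16 methyl (E)-3-[(1S,2S)-1,3,3-trimethyl-2-[2-(2-methyl-1,3-dioxolan-2-yl)ethyl]-4-oxocyclohexyl]prop-2-enoate
Conditions: [(Ph3P)CuH]6 (0.4 equiv), H2O (3 equiv), toluene, rt
Reagents that add atoms: none
Why: Copper hydride conjugate reduction delivers hydride to C1 of the enone, which is far more electrophilic than the equally hindered enoate, and water protonates the copper enolate to the saturated C3 ketone.

Step 10
Reactants: 16 C3 ketone
Product: 17 methyl (E)-3-[(1S,2S,4R)-4-hydroxy-1,3,3-trimethyl-2-[2-(2-methyl-1,3-dioxolan-2-yl)ethyl]cyclohexyl]prop-2-enoate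
Conditions: NaBH4, MeOH, 0 °C
Reagents that add atoms: none
Why: Borohydride reduction of the ketone by axial attack on the face away from the axial C4 and C10 methyls should give the equatorial C3 alcohol without touching the enoate; this centre only masks C3 and is oxidised again in step 13.

Step 11
Reactants: 17 ketal alcohol
Product: 18 methyl (E)-3-[(1S,2S,4R)-4-hydroxy-1,3,3-trimethyl-2-(3-oxobutyl)cyclohexyl]prop-2-enoate
Conditions: 1 M HCl, THF, rt
Reagents that add atoms: water, O
Why: Acid-catalysed ketal hydrolysis frees the C8 methyl ketone; the C3 hydroxyl is trans to the enoate arm across ring A and cannot add to it.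

Step 12
Reactants: 18 ring A keto enoate
Product: 19 methyl 2-[(1S,2S,4aS,6R,8aR)-2,6-dihydroxy-2,5,5,8a-tetramethyldecahydronaphthalen-1-yl]acetate
Conditions: SmI2 (2.5 equiv), MeOH (5 equiv), THF, −78 → 0 °C; cold aq. NH4Cl
Reagents that add atoms: none
Why: Electron transfer from divalent samarium to the C8 methyl ketone gives a samarium-bound ketyl that adds 6-exo-trig to C9, the β-carbon of the (E)-enoate, and a second electron followed by protonation by methanol turns the resulting α-ester radical into the saturated ester. The closest known reaction type is the SmI2-mediated ketyl–olefin cyclisation of keto enoates to trans-2-(alkoxycarbonylmethyl)cycloalkanols. Ring B closes in the 6-exo mode through a chair transition state that is necessarily trans-fused to ring A, because C6 and C9 are already equatorial on C5 and C10. C9 is set by the enoate arm taking the equatorial site of this chair (C9–H axial, anti to the C10 methyl), and C8 by the bulky samarium-bound oxygen taking the equatorial site anti to the enoate, which leaves the C8 methyl axial and the C8 oxygen trans to C11. The step needs chemoselectivity for the ketone–enoate pair and this trans-diequatorial diastereoselectivity; the activated acceptor allows HMPA-free conditions at low temperature, under which the free C3 hydroxyl and the ester are spectators and cold quenching limits lactonisation, while the preset C5 and C10 centres enforce the chair.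

Step 13
Reactants: 19 diol ester
Product: 20 methyl 2-[(1S,2S,4aS,8aR)-2-hydroxy-2,5,5,8a-tetramethyl-6-oxodecahydronaphthalen-1-yl]acetate
Conditions: Dess–Martin periodinane, CH2Cl2, rt
Reagents that add atoms: none
Why: Dess–Martin oxidation can act only on the secondary C3 carbinol, since the C8 carbinol is tertiary.

Step 14
Reactants: 20 C3 ketone hydroxy ester
Product: 21 methyl 2-[(1S,2S,4aS,8aR)-2,5,5,8a-tetramethyl-6-oxo-2-(triethylsilyloxy)decahydronaphthalen-1-yl]acetate
Conditions: TESOTf, 2,6-lutidine, CH2Cl2, −78 → 0 °C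
Reagents that add atoms: triethylsilyl triflate, CC[Si](CC)(CC)OS(=O)(=O)C(F)(F)F
Why: Silylation of the hindered tertiary C8 alcohol with a silyl triflate prevents lactonisation onto C12 and, later, ether formation with the C12 iodide.

Step 15
Reactants: 21 C8 silyl ether ketone
Product: 23 C2=C3 enol triflate ester, via potassium enolate 22 (not isolated)
Conditions: KN(SiMe3)2 (1.05 equiv), THF, −78 °C; PhNTf2, −78 → 0 °C
Reagents that add atoms: N-phenylbis(trifluoromethanesulfonimide), O=S(=O)(N(c1ccccc1)S(=O)(=O)C(F)(F)F)C(F)(F)F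
Why: Enol triflate formation is regiospecific because the ketone can enolise only towards C2 (C4 is quaternary), and the ketone α-hydrogens are more acidic than those of the ester.

Step 16
Reactants: 23 enol triflate ester
Product: 24 C2=C3 vinyl bromide ester
Conditions: Ni(OAc)2·4H2O (10 mol %), 1,5-cyclooctadiene (20 mol %), Zn (20 mol %), LiBr (3 equiv), DMA/THF, rt
Reagents that add atoms: lithium bromide, [Li+].[Br-]
Why: Nickel-catalysed triflate–halide exchange (oxidative addition of the C–OTf bond to zerovalent nickel, anion exchange, reductive elimination) should turn the enol triflate into the vinyl bromide under mild conditions that spare ester and silyl ether.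

Step 17
Reactants: 24 vinyl bromide ester
Product: 25 methyl 2-[(1S,2S,4aS,6R,8aR)-6-bromo-2,5,5,8a-tetramethyl-2-(triethylsilyloxy)decahydronaphthalen-1-yl]acetate
Conditions: Mn(dpm)3 (10 mol %), PhSiH3 (1.5 equiv), t-BuOOH (1.5 equiv), i-PrOH, rt
Reagents that add atoms: none
Why: In this metal-hydride hydrogen-atom-transfer hydrogenation of a haloalkene a hydrogen atom adds to C2, and the α-bromo C3 radical takes its second hydrogen along the axial trajectory on the face away from the axial C4 and C10 methyls, so bromine should end equatorial (the more stable epimer) without C–Br hydrogenolysis.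

Step 18
Reactants: 25 bromo ester
Product: 26 2-[(1S,2S,4aS,6R,8aR)-6-bromo-2,5,5,8a-tetramethyl-2-(triethylsilyloxy)decahydronaphthalen-1-yl]ethanol
Conditions: i-Bu2AlH (2.5 equiv), CH2Cl2, −78 → 0 °C; aq. KNaC4H4O6
Reagents that add atoms: none
Why: Full hydride reduction of the ester gives the C12 alcohol, the aluminium hydride being inert towards the secondary alkyl bromide and the silyl ether.

Step 19
Reactants: 26 C12 alcohol
Product: 27 C12 iodide (1-(2-iodoethyl) analogue of 26)
Conditions: PPh3, I2, imidazole, CH2Cl2, 0 °C → rt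
Reagents that add atoms: iodine, II
Why: Appel-type iodination converts the primary alcohol through its alkoxyphosphonium salt into the iodide by SN2, and the silylated C8 oxygen cannot close a tetrahydrofuran.

Step 20
Reactants: 28 (S)-lactic acid; 29 pivalaldehyde
Product: 30 (2S,5S)-2-tert-butyl-5-methyl-1,3-dioxolan-4-one
Conditions: p-TsOH (cat.), H2SO4 (cat.), pentane, reflux, Dean–Stark; recrystallisation
Reagents that add atoms: none
Why: Acid-catalysed acetalisation under equilibrating conditions favours the cis-2,5-disubstituted dioxolanone, whose new acetal centre stores the lactate configuration (self-regeneration of stereocentres).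

Step 21
Reactants: 30 cis-dioxolanone; 27 C12 iodide
Product: 32 (2S,5R)-2-tert-butyl-5-methyl-5-[2-(decalinyl)ethyl]-1,3-dioxolan-4-one, via lithium dioxolanone enolate 31 (not isolated)
Conditions: LiN(i-Pr)2, 30 (1.5 equiv), THF, −78 °C; then 27, DMPU, −78 → −30 °C
Reagents that add atoms: none
Why: In this diastereoselective enolate alkylation the primary iodide approaches the planar dioxolanone enolate anti to the tert-butyl group, so C12 takes the place of the original lactate hydrogen and C13 is formed with the (R) configuration of the target.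

Step 22
Reactants: 32 alkylated dioxolanone
Product: 33 (2R)-2-methyl-4-(decalinyl)butane-1,2-diol (C13 tertiary OH, C14 primary OH)
Conditions: LiBH4, THF, 0 °C → rt
Reagents that add atoms: none
Why: Hydride reduction of the acylal-type lactone gives the C14 primary alcohol and releases the C13 tertiary alkoxide together with pivalaldehyde (reduced to neopentyl alcohol), while borohydride does not displace the hindered equatorial bromide.

Step 23
Reactants: 33 1,2-diol
Product: 34 (2R)-2-hydroxy-2-methyl-4-(decalinyl)butanal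
Conditions: SO3·pyridine, DMSO, Et3N, CH2Cl2, 0 °C
Reagents that add atoms: none
Why: Parikh–Doering oxidation converts only the primary alcohol, the tertiary C13 carbinol being unoxidisable and activated-DMSO conditions avoiding glycol cleavage.

Step 24
Reactants: 34 α-hydroxy aldehyde
Product: 35 8-O-triethylsilyl ether of the target
Conditions: Ph3PCH3Br (3 equiv), KN(SiMe3)2 (2.9 equiv), THF, 0 °C; then 34, 0 °C → rt
Reagents that add atoms: methyltriphenylphosphonium bromide, C[P+](c1ccccc1)(c1ccccc1)c1ccccc1.[Br-]
Why: Wittig methylenation with excess ylide tolerates the free tertiary hydroxyl and installs C15, and the quaternary C13 cannot epimerise.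

Step 25
Reactants: 35 8-O-triethylsilyl ether
Product: 36 (3R,5S,8S,9S,10R,13R)-3-bromolabd-14-ene-8,13-diol (target)
Conditions: Bu4NF, THF, rt → 45 °C
Reagents that add atoms: none
Why: Fluoride-mediated desilylation frees the C8 alcohol; the equatorial, neopentyl-type bromide has no anti-periplanar hydrogen, so neither elimination nor substitution should compete.

Compound list ("decalinyl" in names 32–34 = the (1S,2S,4aS,6R,8aR)-6-bromo-2,5,5,8a-tetramethyl-2-(triethylsilyloxy)decahydronaphthalen-1-yl group)

1 | ethyl levulinate | CCOC(=O)CCC(C)=O | starting material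
2 | ethyl 3-(2-methyl-1,3-dioxolan-2-yl)propanoate | CCOC(=O)CCC1(C)OCCO1 | intermediate
3 | 3-(2-methyl-1,3-dioxolan-2-yl)propanal | O=CCCC1(C)OCCO1 | intermediate
4 | 2-(triphenylphosphoranylidene)propanal | CC(C=O)=P(c1ccccc1)(c1ccccc1)c1ccccc1 | starting material
5 | (E)-2-methyl-5-(2-methyl-1,3-dioxolan-2-yl)pent-2-enal | O=C/C(C)=C/CCC1(C)OCCO1 | intermediate
6 | but-3-en-2-one | C=CC(C)=O | starting material
7 | 2-(tert-butyldimethylsilyloxy)buta-1,3-diene | C=CC(=C)O[Si](C)(C)C(C)(C)C | intermediate
8 | (1R,6R)-4-(tert-butyldimethylsilyloxy)-1-methyl-6-[2-(2-methyl-1,3-dioxolan-2-yl)ethyl]cyclohex-3-ene-1-carbaldehyde | O=C[C@]1(C)CC=C(O[Si](C)(C)C(C)(C)C)C[C@H]1CCC2(C)OCCO2 | intermediate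
9 | trimethyl phosphonoacetate | COC(=O)CP(=O)(OC)OC | starting material
10 | methyl (E)-3-[(1R,6R)-4-(tert-butyldimethylsilyloxy)-1-methyl-6-[2-(2-methyl-1,3-dioxolan-2-yl)ethyl]cyclohex-3-en-1-yl]prop-2-enoate | COC(=O)/C=C/[C@]1(C)CC=C(O[Si](C)(C)C(C)(C)C)C[C@H]1CCC2(C)OCCO2 | intermediate
11 | methyl (E)-3-[(1S,6R)-1-methyl-6-[2-(2-methyl-1,3-dioxolan-2-yl)ethyl]-4-oxocyclohex-2-en-1-yl]prop-2-enoate | COC(=O)/C=C/[C@]1(C)C=CC(=O)C[C@H]1CCC2(C)OCCO2 | intermediate
12 | lithium dienolate of 11 (C3–OLi, C3=C4) | COC(=O)/C=C/[C@]1(C)C=CC([O-])=C[C@H]1CCC2(C)OCCO2.[Li+] | intermediate (not isolated)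
13 | C4-monomethyl enone (methyl trans to the C5 side chain; either epimer serves) | COC(=O)/C=C/[C@]1(C)C=CC(=O)[C@H](C)[C@H]1CCC2(C)OCCO2 | intermediate (not isolated)
14 | lithium dienolate of 13 | COC(=O)/C=C/[C@]1(C)C=CC([O-])=C(C)[C@H]1CCC2(C)OCCO2.[Li+] | intermediate (not isolated)
15 | methyl (E)-3-[(1S,6S)-1,5,5-trimethyl-6-[2-(2-methyl-1,3-dioxolan-2-yl)ethyl]-4-oxocyclohex-2-en-1-yl]prop-2-enoate | COC(=O)/C=C/[C@]1(C)C=CC(=O)C(C)(C)[C@H]1CCC2(C)OCCO2 | intermediate
16 | methyl (E)-3-[(1S,2S)-1,3,3-trimethyl-2-[2-(2-methyl-1,3-dioxolan-2-yl)ethyl]-4-oxocyclohexyl]prop-2-enoate | COC(=O)/C=C/[C@]1(C)CCC(=O)C(C)(C)[C@H]1CCC2(C)OCCO2 | intermediate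
17 | methyl (E)-3-[(1S,2S,4R)-4-hydroxy-1,3,3-trimethyl-2-[2-(2-methyl-1,3-dioxolan-2-yl)ethyl]cyclohexyl]prop-2-enoate | COC(=O)/C=C/[C@]1(C)CC[C@@H](O)C(C)(C)[C@H]1CCC2(C)OCCO2 | intermediate
18 | methyl (E)-3-[(1S,2S,4R)-4-hydroxy-1,3,3-trimethyl-2-(3-oxobutyl)cyclohexyl]prop-2-enoate (key-step precursor) | COC(=O)/C=C/[C@]1(C)CC[C@@H](O)C(C)(C)[C@H]1CCC(C)=O | intermediate
19 | methyl 2-[(1S,2S,4aS,6R,8aR)-2,6-dihydroxy-2,5,5,8a-tetramethyldecahydronaphthalen-1-yl]acetate (key-step product) | COC(=O)C[C@H]1[C@]2(C)CC[C@@H](O)C(C)(C)[C@H]2CC[C@]1(C)O | intermediate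
20 | methyl 2-[(1S,2S,4aS,8aR)-2-hydroxy-2,5,5,8a-tetramethyl-6-oxodecahydronaphthalen-1-yl]acetate | COC(=O)C[C@H]1[C@]2(C)CCC(=O)C(C)(C)[C@H]2CC[C@]1(C)O | intermediate
21 | methyl 2-[(1S,2S,4aS,8aR)-2,5,5,8a-tetramethyl-6-oxo-2-(triethylsilyloxy)decahydronaphthalen-1-yl]acetate | COC(=O)C[C@H]1[C@]2(C)CCC(=O)C(C)(C)[C@H]2CC[C@]1(C)O[Si](CC)(CC)CC | intermediate
22 | potassium enolate of 21 (C3–OK, C2=C3) | COC(=O)C[C@H]1[C@]2(C)CC=C([O-])C(C)(C)[C@H]2CC[C@]1(C)O[Si](CC)(CC)CC.[K+] | intermediate (not isolated)
23 | C2=C3 enol triflate of 21 (C3–OTf; other centres as in 21) | COC(=O)C[C@H]1[C@]2(C)CC=C(OS(=O)(=O)C(F)(F)F)C(C)(C)[C@H]2CC[C@]1(C)O[Si](CC)(CC)CC | intermediate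
24 | C2=C3 vinyl bromide (C3–Br; other centres as in 21) | COC(=O)C[C@H]1[C@]2(C)CC=C(Br)C(C)(C)[C@H]2CC[C@]1(C)O[Si](CC)(CC)CC | intermediate
25 | methyl 2-[(1S,2S,4aS,6R,8aR)-6-bromo-2,5,5,8a-tetramethyl-2-(triethylsilyloxy)decahydronaphthalen-1-yl]acetate | COC(=O)C[C@H]1[C@]2(C)CC[C@@H](Br)C(C)(C)[C@H]2CC[C@]1(C)O[Si](CC)(CC)CC | intermediate
26 | 2-[(1S,2S,4aS,6R,8aR)-6-bromo-2,5,5,8a-tetramethyl-2-(triethylsilyloxy)decahydronaphthalen-1-yl]ethanol | OCC[C@H]1[C@]2(C)CC[C@@H](Br)C(C)(C)[C@H]2CC[C@]1(C)O[Si](CC)(CC)CC | intermediate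
27 | C12 iodide: 1-(2-iodoethyl) analogue of 26 | ICC[C@H]1[C@]2(C)CC[C@@H](Br)C(C)(C)[C@H]2CC[C@]1(C)O[Si](CC)(CC)CC | intermediate
28 | (S)-lactic acid | C[C@H](O)C(=O)O | starting material
29 | pivalaldehyde | CC(C)(C)C=O | starting material
30 | (2S,5S)-2-tert-butyl-5-methyl-1,3-dioxolan-4-one | C[C@@H]1O[C@H](C(C)(C)C)OC1=O | intermediate
31 | lithium enolate of 30 | CC1=C([O-])O[C@@H](C(C)(C)C)O1.[Li+] | intermediate (not isolated)
32 | (2S,5R)-2-tert-butyl-5-methyl-5-[2-(decalinyl)ethyl]-1,3-dioxolan-4-one | C[C@]1(CC[C@H]2[C@]3(C)CC[C@@H](Br)C(C)(C)[C@H]3CC[C@]2(C)O[Si](CC)(CC)CC)O[C@H](C(C)(C)C)OC1=O | intermediate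
33 | (2R)-2-methyl-4-(decalinyl)butane-1,2-diol | OC[C@](C)(O)CC[C@H]1[C@]2(C)CC[C@@H](Br)C(C)(C)[C@H]2CC[C@]1(C)O[Si](CC)(CC)CC | intermediate
34 | (2R)-2-hydroxy-2-methyl-4-(decalinyl)butanal | O=C[C@](C)(O)CC[C@H]1[C@]2(C)CC[C@@H](Br)C(C)(C)[C@H]2CC[C@]1(C)O[Si](CC)(CC)CC | intermediate
35 | 8-O-triethylsilyl ether of the target | C=C[C@](C)(O)CC[C@H]1[C@]2(C)CC[C@@H](Br)C(C)(C)[C@H]2CC[C@]1(C)O[Si](CC)(CC)CC | intermediate
36 | (3R,5S,8S,9S,10R,13R)-3-bromolabd-14-ene-8,13-diol = (1S,2S,4aS,6R,8aR)-6-bromo-1-[(3R)-3-hydroxy-3-methylpent-4-en-1-yl]-2,5,5,8a-tetramethyldecahydronaphthalen-2-ol | C=C[C@](C)(O)CC[C@H]1[C@]2(C)CC[C@@H](Br)C(C)(C)[C@H]2CC[C@]1(C)O | target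

Total step count: 25. Longest linear sequence: 23 steps (steps 1–3, 5–19 and 21–25, from ethyl levulinate); steps 4 and 20 prepare the diene and the dioxolanone on side branches.

Steps most likely to fail

Step 5 (Diels–Alder). The trisubstituted enal may react sluggishly, the cationic boron catalyst may be sequestered by or may ionise the dioxolane, and facial discrimination may be insufficient. The fallback gives up asymmetric catalysis for racemic synthesis and resolution. Setting out from 5 and 7, the cycloaddition would be promoted by an achiral Lewis acid (Me2AlCl, CH2Cl2, −78 °C), which gives 8 together with the mirror-image aldehyde F1. The mixture would be carried through the chemistry of steps 6 and 7 unchanged, giving alongside 10 and 11 the mirror-image silyl enol ether enoate F2 and the mirror-image enone F3. The racemic, UV-active enone would then be resolved by preparative chromatography on a chiral stationary phase (amylose tris(3,5-dimethylphenylcarbamate), supercritical CO2/MeOH), and the route is rejoined at 11.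

Step 12 (key cyclisation). The ketyl or the enoate may be reduced without ring closure, and the alkoxide may lactonise onto C12. Diastereoselection may also erode, because the required chair places the C8 methyl 1,3-diaxial to the C10 methyl. The fallback keeps the C8–C9 bond but generates the C8 radical by hydrogen-atom transfer instead of electron transfer. Setting out from 18, double silylation (TBSOTf, Et3N, CH2Cl2, 0 °C) would give the bis-silyl enol ether F4, drawn as the terminal enol ether; internal isomers lead to the same radical. An iron hydride (Fe(acac)3, PhSiH3, EtOH/ethylene glycol, 60 °C) would add a hydrogen atom to the enol ether, and the tertiary α-silyloxy C8 radical should add 6-exo to the enoate, as in reductive olefin coupling with silyl enol ether donors. This gives the bis-silyl ether ester F5, whose silylated C8 oxygen cannot lactonise. Global desilylation (HF·pyridine, THF) returns to 19.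

Step 17 (bromoalkene hydrogenation). Hydrogen may be delivered to the C3 radical from the wrong face, bromine may be lost by over-reduction, and hydrogen-atom transfer to the hindered, electron-poor alkene may be slow. The fallback leaves radical chemistry for heterogeneous syn-hydrogenation, leading from 24 directly to 25 (H2, 1 atm, Rh/Al2O3, EtOAc, rt). Both hydrogens should then arrive on the face opposite the axial C4 and C10 methyls, so that bromine again ends equatorial by kinetic facial control, and rhodium on alumina is the classical catalyst for saturating vinylic halides with little hydrogenolysis. It makes no new compound (F0).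

Further compounds
F1 | step 5 | enantiomer of 8, (1S,6S)-4-(tert-butyldimethylsilyloxy)-1-methyl-6-[2-(2-methyl-1,3-dioxolan-2-yl)ethyl]cyclohex-3-ene-1-carbaldehyde | O=C[C@@]1(C)CC=C(O[Si](C)(C)C(C)(C)C)C[C@@H]1CCC2(C)OCCO2
F2 | step 5 | enantiomer of 10 | COC(=O)/C=C/[C@@]1(C)CC=C(O[Si](C)(C)C(C)(C)C)C[C@@H]1CCC2(C)OCCO2
F3 | step 5 | enantiomer of 11 | COC(=O)/C=C/[C@@]1(C)C=CC(=O)C[C@@H]1CCC2(C)OCCO2
F4 | step 12 | methyl (E)-3-[(1S,2S,4R)-4-(tert-butyldimethylsilyloxy)-2-[3-(tert-butyldimethylsilyloxy)but-3-enyl]-1,3,3-trimethylcyclohexyl]prop-2-enoate | COC(=O)/C=C/[C@]1(C)CC[C@@H](O[Si](C)(C)C(C)(C)C)C(C)(C)[C@H]1CCC(=C)O[Si](C)(C)C(C)(C)C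
F5 | step 12 | 3,8-bis-O-(tert-butyldimethylsilyl) ether of 19 | COC(=O)C[C@H]1[C@]2(C)CC[C@@H](O[Si](C)(C)C(C)(C)C)C(C)(C)[C@H]2CC[C@]1(C)O[Si](C)(C)C(C)(C)C
F0 | step 17 | none | none
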